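Ring B is taken from (R)-carvone and ring A (C1–C5, C10; labdane numbering) is closed last by a reductive Heck cyclization. The disconnection is the C3–C4 bond: the gem-dimethyl quaternary carbon C4, next to the ring-fusion methine C5, is the isopropenyl group of carvone, and the C2=C3 alkene (later the cis-2,3-diol) is a (Z)-3-iodoallyl arm on the quaternary C10. In one operation a 6-exo carbopalladation forms ring A, makes C4 quaternary and turns the isopropenyl CH2 into its second methyl. The precursor is a 6,6-dialkylated carvone in which the C5 and C10 arms are trans, so the trans ring fusion is set before the ring exists.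

Key step: step 5

Remark: the target is taken as drawn, (2R,3S,5S,8R,9S,10S) in labdane numbering (ring A = C1–C5, C10; ring B = C5–C10; side chain C11–C16), i.e. 2α-OAc, 3α-OH, 8α-CH3, 9β-OH with the side chain α, and a trans ring fusion; this numbering is used for all bicyclic compounds below.

Step 1
Reactants: 1 ethyl (2Z)-3-iodoprop-2-enoate
Product: 2 (2Z)-3-iodoprop-2-en-1-ol
Conditions: i-Bu2AlH (2.2 equiv), CH2Cl2, −78 to 0 °C; then H2O
Reagents that add atoms: none
Why: Hydride reduction of the ester by i-Bu2AlH at low temperature should give the allylic alcohol without touching the alkenyl iodide or its Z geometry.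

Step 2
Reactants: 2 (2Z)-3-iodoprop-2-en-1-ol
Product: 3 (1Z)-3-bromo-1-iodoprop-1-ene
Conditions: CBr4, PPh3, CH2Cl2, 0 °C
Reagents that add atoms: carbon tetrabromide, BrC(Br)(Br)Br
Why: Appel bromination converts the primary allylic alcohol into the bromide under neutral conditions, so the Z-alkenyl iodide should survive unchanged.

Step 3
Reactants: 4 (R)-(−)-carvone, (5R)-2-methyl-5-(prop-1-en-2-yl)cyclohex-2-en-1-one
Product: 6 (5R,6RS)-2,6-dimethyl-5-(prop-1-en-2-yl)cyclohex-2-en-1-one, via lithium dienolate 5 (not isolated)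
Conditions: LiN(i-Pr)2, THF, −78 °C; then MeI, −78 to 0 °C
Reagents that add atoms: iodomethane, CI
Why: Kinetic deprotonation at the α′-carbon (the future C10) gives the cross-conjugated lithium dienolate, which is C-methylated (enolate alkylation); the new centre is made planar again in step 4, so its epimer composition does not matter.

Step 4
Reactants: 6 (5R,6RS)-2,6-dimethyl-5-(prop-1-en-2-yl)cyclohex-2-en-1-one; 3 (1Z)-3-bromo-1-iodoprop-1-ene
Product: 8 (5S,6S)-6-[(2Z)-3-iodoprop-2-en-1-yl]-2,6-dimethyl-5-(prop-1-en-2-yl)cyclohex-2-en-1-one, via lithium dienolate 7 (not isolated)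
Conditions: LiN(i-Pr)2, THF, −78 °C; then 3, DMPU, −78 to −20 °C
Reagents that add atoms: none
Why: Enolate alkylation (SN2 at the allylic bromide) of the methyl-substituted enolate should occur anti to the neighbouring C5 isopropenyl group, which sits pseudoaxial to avoid allylic strain with the enolate methyl, so the iodoallyl arm on the new quaternary C10 ends up trans to the isopropenyl group and the methyl cis to it (substrate control).

Step 5
Reactants: 8 (5S,6S)-6-[(2Z)-3-iodoprop-2-en-1-yl]-2,6-dimethyl-5-(prop-1-en-2-yl)cyclohex-2-en-1-one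
Product: 9 (4aS,8aS)-2,5,5,8a-tetramethyl-4a,5,8,8a-tetrahydronaphthalen-1(4H)-one
Conditions: Pd(OAc)2 (10 mol %), PPh3 (20 mol %), HCO2Na (2 equiv), n-Bu4NCl (1 equiv), DMF, 80 °C
Reagents that add atoms: none
Why: Zerovalent palladium (formed from Pd(OAc)2 and PPh3) inserts into the alkenyl C3–I bond, the alkenylpalladium adds syn across the isopropenyl C4=CH2 bond, and the resulting neopentyl-type alkylpalladium, which has no β-hydrogen, exchanges iodide for formate, loses CO2 and reductively eliminates C–H, so the former =CH2 becomes the second methyl on C4. The closest known reaction type is the reductive Heck cyclization (carbopalladation followed by hydride capture), the standard way to turn a 2-propenyl group into a gem-dimethyl quaternary carbon. Ring A is closed through the C3–C4 bond in a 6-exo-trig mode, and the C2=C3 alkene of the iodoallyl arm is kept as the ring alkene. No new stereocentre is formed, because C4 ends with two identical methyls; the trans ring fusion is inherited from the trans C5 and C10 arms fixed in step 4, which are both equatorial in the cyclizing conformer. The step needs carbopalladation to outrun hydride capture at the alkenylpalladium stage and exo insertion to outrun endo insertion; the Z geometry holds C3 next to C4, the quaternary C10 favours the folded conformer, and a six-membered exo ring is preferred to a seven-membered endo ring. The ring-B enone is not a partner for the alkenylpalladium for reasons of distance, and excess formate should trap the alkylpalladium before it can re-insert into the new C2=C3 alkene.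

Step 6
Reactants: 9 (4aS,8aS)-2,5,5,8a-tetramethyl-4a,5,8,8a-tetrahydronaphthalen-1(4H)-one
Product: 11 (2R,4aS,8aS)-2,5,5,8a-tetramethyl-3,4,4a,5,8,8a-hexahydronaphthalen-1(2H)-one, via lithium enolate 10 (not isolated)
Conditions: LiBH(s-Bu)3 (1.1 equiv), THF, −78 °C; MeOH; then NaOMe (cat.), MeOH, rt
Reagents that add atoms: none
Why: Conjugate (1,4) hydride reduction of the cyclohexenone, whose carbonyl is shielded by the quaternary C10, gives the enolate, and protonation followed by NaOMe equilibration should place the C8 methyl equatorial (8α), because the axial epimer would be syn-diaxial to the C10 methyl (thermodynamic control); the isolated C2=C3 alkene is inert.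

Step 7
Reactants: 11 (2R,4aS,8aS)-2,5,5,8a-tetramethyl-3,4,4a,5,8,8a-hexahydronaphthalen-1(2H)-one
Product: 12 (1S,2R,4aS,8aS)-1-ethenyl-2,5,5,8a-tetramethyl-1,2,3,4,4a,5,8,8a-octahydronaphthalen-1-ol
Conditions: CH2=CHMgBr, CeCl3, THF, −78 to 0 °C; aq. NH4Cl
Reagents that add atoms: vinylmagnesium bromide, C=C[Mg]Br
Why: 1,2-Addition of the weakly basic vinylcerium reagent (organocerium carbonyl addition) should suppress enolization of the hindered ketone and occur axially from the α face, anti to the axial C10 methyl, giving the equatorial 9β-hydroxyl and the 9α-vinyl group.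

Step 8
Reactants: 13 methyl 3-oxobutanoate
Product: 14 methyl (2E)-3-{[(trifluoromethyl)sulfonyl]oxy}but-2-enoate
Conditions: Tf2O, aq. Me4NOH, hexane, 5 °C
Reagents that add atoms: trifluoromethanesulfonic anhydride, O=S(=O)(OS(=O)(=O)C(F)(F)F)C(F)(F)F
Why: O-Sulfonylation of the β-keto ester enolate with a non-chelating tetramethylammonium counter-ion should favour the E enol triflate, in which the triflate is trans to the ester.

Step 9
Reactants: 12 (1S,2R,4aS,8aS)-1-ethenyl-2,5,5,8a-tetramethyl-1,2,3,4,4a,5,8,8a-octahydronaphthalen-1-ol; 14 methyl (2E)-3-{[(trifluoromethyl)sulfonyl]oxy}but-2-enoate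
Product: 16 methyl (2E)-5-[(1S,2R,4aS,8aS)-1-hydroxy-2,5,5,8a-tetramethyl-1,2,3,4,4a,5,8,8a-octahydronaphthalen-1-yl]-3-methylpent-2-enoate, via alkylborane 15 (not isolated)
Conditions: 9-BBN-H dimer, THF, 0 °C to rt; then 14, PdCl2(dppf) (5 mol %), aq. K3PO4, DMF, rt
Reagents that add atoms: none
Why: Anti-Markovnikov hydroboration by 9-BBN-H is selective for the monosubstituted vinyl group over the hindered ring alkene, and the B-alkyl Suzuki–Miyaura coupling proceeds with retention at the enol triflate, which fixes the 13E geometry.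

Step 10
Reactants: 16 methyl (2E)-5-[(1S,2R,4aS,8aS)-1-hydroxy-2,5,5,8a-tetramethyl-1,2,3,4,4a,5,8,8a-octahydronaphthalen-1-yl]-3-methylpent-2-enoate
Product: 17 methyl (2E)-5-[(1S,2R,4aS,6S,7R,8aS)-1,6,7-trihydroxy-2,5,5,8a-tetramethyldecahydronaphthalen-1-yl]-3-methylpent-2-enoate
Conditions: OsO4 (5 mol %), NMO (1.2 equiv), acetone/H2O, 0 °C to rt
Reagents that add atoms: osmium tetroxide, O=[Os](=O)(=O)=O; N-methylmorpholine N-oxide, C[N+]1([O-])CCOCC1; water, O
Why: Upjohn syn-dihydroxylation by electrophilic OsO4 should prefer the isolated C2=C3 alkene to the electron-poor conjugated enoate and attack from the α face, opposite the axial 4β and 10β methyls, giving the 2α,3α-diol.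

Step 11
Reactants: 17 methyl (2E)-5-[(1S,2R,4aS,6S,7R,8aS)-1,6,7-trihydroxy-2,5,5,8a-tetramethyldecahydronaphthalen-1-yl]-3-methylpent-2-enoate
Product: 18 methyl (2E)-5-[(1S,2R,4aS,6S,7R,8aS)-7-(acetyloxy)-1,6-dihydroxy-2,5,5,8a-tetramethyldecahydronaphthalen-1-yl]-3-methylpent-2-enoate (CNP0135744.1)
Conditions: Ac2O (1.1 equiv), pyridine, CH2Cl2, 0 °C
Reagents that add atoms: acetic anhydride, CC(=O)OC(C)=O
Why: Acylation should be kinetically selective for the equatorial C2 hydroxyl, since the axial, neopentyl C3 hydroxyl and the tertiary C9 hydroxyl react far more slowly (regioselective esterification).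

Compound list
1 | ethyl (2Z)-3-iodoprop-2-enoate | CCOC(=O)/C=C\I | starting material
2 | (2Z)-3-iodoprop-2-en-1-ol | OC/C=C\I | intermediate
3 | (1Z)-3-bromo-1-iodoprop-1-ene | BrC/C=C\I | intermediate
4 | (R)-(−)-carvone, (5R)-2-methyl-5-(prop-1-en-2-yl)cyclohex-2-en-1-one | O=C1C(C)=CC[C@@H](C(C)=C)C1 | starting material
5 | lithium dienolate of 4 (O–Li on the carbonyl carbon, new C=C to the α′-carbon) | [Li]OC1=C[C@H](C(C)=C)CC=C1C | intermediate
6 | (5R,6RS)-2,6-dimethyl-5-(prop-1-en-2-yl)cyclohex-2-en-1-one (epimers at C6) | O=C1C(C)=CC[C@@H](C(C)=C)C1C | intermediate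
7 | lithium dienolate of 6 | [Li]OC1=C(C)[C@H](C(C)=C)CC=C1C | intermediate
8 | (5S,6S)-6-[(2Z)-3-iodoprop-2-en-1-yl]-2,6-dimethyl-5-(prop-1-en-2-yl)cyclohex-2-en-1-one | O=C1C(C)=CC[C@@H](C(C)=C)[C@]1(C)C/C=C\I | intermediate
9 | (4aS,8aS)-2,5,5,8a-tetramethyl-4a,5,8,8a-tetrahydronaphthalen-1(4H)-one (trans-fused) | O=C1C(C)=CC[C@H]2C(C)(C)C=CC[C@@]21C | intermediate
10 | lithium enolate of 11 (C8=C9, O–Li on C9) | [Li]OC1=C(C)CC[C@H]2C(C)(C)C=CC[C@@]21C | intermediate
11 | (2R,4aS,8aS)-2,5,5,8a-tetramethyl-3,4,4a,5,8,8a-hexahydronaphthalen-1(2H)-one | O=C1[C@H](C)CC[C@H]2C(C)(C)C=CC[C@@]21C | intermediate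
12 | (1S,2R,4aS,8aS)-1-ethenyl-2,5,5,8a-tetramethyl-1,2,3,4,4a,5,8,8a-octahydronaphthalen-1-ol | C=C[C@]1(O)[C@H](C)CC[C@H]2C(C)(C)C=CC[C@@]21C | intermediate
13 | methyl 3-oxobutanoate | COC(=O)CC(C)=O | starting material
14 | methyl (2E)-3-{[(trifluoromethyl)sulfonyl]oxy}but-2-enoate | COC(=O)/C=C(\C)OS(=O)(=O)C(F)(F)F | intermediate
15 | B-alkyl-9-borabicyclo[3.3.1]nonane from 12 (boron on C12) | B3(C4CCCC3CCC4)CC[C@]1(O)[C@H](C)CC[C@H]2C(C)(C)C=CC[C@@]21C | intermediate
16 | methyl (2E)-5-[(1S,2R,4aS,8aS)-1-hydroxy-2,5,5,8a-tetramethyl-1,2,3,4,4a,5,8,8a-octahydronaphthalen-1-yl]-3-methylpent-2-enoate | COC(=O)/C=C(\C)CC[C@]1(O)[C@H](C)CC[C@H]2C(C)(C)C=CC[C@@]21C | intermediate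
17 | methyl (2E)-5-[(1S,2R,4aS,6S,7R,8aS)-1,6,7-trihydroxy-2,5,5,8a-tetramethyldecahydronaphthalen-1-yl]-3-methylpent-2-enoate | COC(=O)/C=C(\C)CC[C@]1(O)[C@H](C)CC[C@H]2C(C)(C)[C@H](O)[C@H](O)C[C@@]21C | intermediate
18 | methyl (2E)-5-[(1S,2R,4aS,6S,7R,8aS)-7-(acetyloxy)-1,6-dihydroxy-2,5,5,8a-tetramethyldecahydronaphthalen-1-yl]-3-methylpent-2-enoate | COC(=O)/C=C(\C)CC[C@]1(O)[C@H](C)CC[C@H]2C(C)(C)[C@H](O)[C@H](OC(C)=O)C[C@@]21C | target

Total step count: 11.
Longest linear sequence: 9 steps (steps 1, 2, 4, 5, 6, 7, 9, 10, 11); from carvone it is 8 steps.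

Steps most likely to fail

Step 5 (key step). The alkenylpalladium may be reduced by formate before it adds to the isopropenyl group, or the neopentyl-type alkylpalladium may re-insert into the new C2=C3 alkene (3-exo closure and rearrangement) before hydride capture. The fallback sets out from 6 and comes back at 9, and it closes ring A by a radical instead of an organopalladium route. Dienolate 7, made from 6 with LiN(i-Pr)2, would be added to acrylonitrile (Michael addition, again anti to the isopropenyl group) to give the cyanoethyl ketone F1. Hydrogen-atom transfer from an iron hydride (Fe(acac)3, PhSiH3, EtOH, 60 °C) to the isopropenyl group would give the tertiary C4 radical, which closes ring A by 6-exo-dig attack on the nitrile carbon. The resulting cyclic ketimine F2 would be hydrolysed on acidic work-up to the 3,9-dioxo compound F3. Kinetic deprotonation at C2 (KN(SiMe3)2, PhNTf2, THF, −78 °C; the ring-B enone has no α-hydrogen) would give the C3 enol triflate F4. Palladium-catalysed formate reduction (Pd(OAc)2, PPh3, HCO2H, n-Bu3N, DMF, 60 °C) would then give 9.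

Step 10. Osmylation may lose chemoselectivity (attack on the side-chain enoate) or facial selectivity once the axial side chain is present. The fallback sets out from 11 and comes back at 17, and it moves the dihydroxylation to a stage with a single alkene. OsO4/NMO on 11 would give the 2α,3α-diol ketone F5, and 2,2-dimethoxypropane with p-TsOH (cat.) would give its acetonide F6. CH2=CHMgBr/CeCl3 would give the 9β-hydroxy-9α-vinyl acetonide F7. 9-BBN-H would give the alkylborane F8, and coupling with 14 (PdCl2(dppf), aq. K3PO4) would give the acetonide ester F9. Aqueous AcOH at 40 °C would release 17.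

Step 7. The hindered, enolizable ketone may be deprotonated instead of attacked, or the facial selectivity may erode. The fallback sets out from 11 and comes back at 12, and it uses a linear, weakly basic alkynyl nucleophile followed by partial reduction. LiC≡CSiMe3 (THF, −78 to 0 °C) would add axially to give the silylalkynyl carbinol F10. K2CO3 in MeOH would give the ethynyl carbinol F11. Semi-hydrogenation (H2, Pd on CaCO3 poisoned with Pb(OAc)2, quinoline) would give 12.

Further compounds
F1 | step 5 | 3-[(1S,6S)-1,3-dimethyl-2-oxo-6-(prop-1-en-2-yl)cyclohex-3-en-1-yl]propanenitrile | O=C1C(C)=CC[C@@H](C(C)=C)[C@]1(C)CCC#N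
F2 | step 5 | (4aS,8aS)-6-imino-2,5,5,8a-tetramethyl-4a,5,6,7,8,8a-hexahydronaphthalen-1(4H)-one (C3 ketimine, not isolated) | O=C1C(C)=CC[C@H]2C(C)(C)C(=N)CC[C@@]21C
F3 | step 5 | (4aS,8aS)-2,5,5,8a-tetramethyl-4a,5,8,8a-tetrahydronaphthalene-1,6(4H,7H)-dione (3,9-dioxo compound) | O=C1C(C)=CC[C@H]2C(C)(C)C(=O)CC[C@@]21C
F4 | step 5 | (4aS,8aS)-1,1,4a,6-tetramethyl-5-oxo-1,4,4a,5,8,8a-hexahydronaphthalen-2-yl trifluoromethanesulfonate | O=C1C(C)=CC[C@H]2C(C)(C)C(OS(=O)(=O)C(F)(F)F)=CC[C@@]21C
F5 | step 10 | (2R,4aS,6S,7R,8aS)-6,7-dihydroxy-2,5,5,8a-tetramethyloctahydronaphthalen-1(2H)-one | O=C1[C@H](C)CC[C@H]2C(C)(C)[C@H](O)[C@H](O)C[C@@]21C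
F6 | step 10 | 2α,3α-O-isopropylidene acetal (acetonide) of F5 | O=C1[C@H](C)CC[C@H]2C(C)(C)[C@H](O3)[C@H](OC3(C)C)C[C@@]21C
F7 | step 10 | 9β-hydroxy-9α-vinyl acetonide (vinyl adduct of F6) | C=C[C@]1(O)[C@H](C)CC[C@H]2C(C)(C)[C@H](O3)[C@H](OC3(C)C)C[C@@]21C
F8 | step 10 | B-alkyl-9-borabicyclo[3.3.1]nonane from F7 (boron on C12) | B3(C4CCCC3CCC4)CC[C@]1(O)[C@H](C)CC[C@H]2C(C)(C)[C@H](O5)[C@H](OC5(C)C)C[C@@]21C
F9 | step 10 | 2α,3α-O-isopropylidene acetal (acetonide) of 17 | COC(=O)/C=C(\C)CC[C@]1(O)[C@H](C)CC[C@H]2C(C)(C)[C@H](O3)[C@H](OC3(C)C)C[C@@]21C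
F10 | step 7 | 9β-hydroxy-9α-[(trimethylsilyl)ethynyl] analogue of 12 | C[Si](C)(C)C#C[C@]1(O)[C@H](C)CC[C@H]2C(C)(C)C=CC[C@@]21C
F11 | step 7 | 9β-hydroxy-9α-ethynyl analogue of 12 | C#C[C@]1(O)[C@H](C)CC[C@H]2C(C)(C)C=CC[C@@]21C
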